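(The numbers in the tables were computed for an exercise.)

Amounts first: teal gets 3.0 mM of X, blue 10 mM, and D saturates at 0.35 mM.

| flask | X | D | temperature | remark | time |
|---|---|---|---|---|---|
| east | 3.3 mM (in portions, 3) | 0.35 mM (held) | 75 °C | run made earlier; portions every 3.0 h |  |
| west | 13 mM (in portions, 3) | 0.35 mM (held) | 90 °C | run made earlier; portions every 3.0 h |  |
| teal | 3.0 mM | 0.35 mM | 90 °C | everything together at the start | 20 h |
| blue | 10 mM (in portions, 3) | 0.35 mM (held) | 90 °C | the portions of X follow each other after 3.0 h, the first at the start | 20 h |

| run | time / h | J / % |
|---|---|---|
| east | 1.33 | 1 |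
| east | 4.00 | 6 |
| east | 8.00 | 12 |
| east | 10.0 | 18 |
| east | 15.0 | 23 |
| east | 20.0 | 26 |
| west | 0.833 | 0 |
| west | 1.33 | 2 |
| west | 2.00 | 3 |
| west | 4.00 | 7 |
| west | 6.00 | 11 |
| west | 10.0 | 18 |

(readings scatter by 1.5 percentage points)

- the analysis behind the earlier runs scatters by 1.5 percentage points, standard deviation
- at the start none of D is in solution

- the flask that ends with the higher amount of J, in percent of the X charged, or "neither" when 2 percentage points or less lies between them (teal / blue / neither)
- final J, as a percentage of the X charged, in teal
- final J, as a percentage of the X charged, in blue

Blue's load is 1.46 and teal's is 0.933. Load here means the log to base ten of the whole charge of X over saturated D. It counts powers of ten. East stands at 0.974 and west at 1.57.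

Two chemists dispute this. The first says D is held, so X goes pseudo-first-order and the percent ignores load. East and west both read 18% at 10.0 h, though 0.595 of load lies between them. So teal and blue should end level, near east's 26% at 20.0 h.

The second objects that east ran at 75 °C and west at 90 °C, so those equal readings mix two effects. Perhaps “heating speeds things up while high X holds the rate back through saturation or inhibition”. West is then the guide for blue, since both are hot and blue's load is a little lower. Teal is hot too, with a load close to east's. The second's numbers are the forecast: teal 38%, blue 29%, and the higher flask teal. The first's view, fitted as first order each way with all reacted X read as J, answers neither, with blue at 27.0%.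

The simulation ends teal at 28.3% and blue at 23.3%. The higher flask is teal, so the second wins the direction, but both numbers stood too high.

    D ⇌ G, rate k1*(csat - [G]) (kL = 1.57 h⁻¹)
    2 X → L (k = 11.7 M⁻¹ h⁻¹, Ea = 94.0 kJ mol⁻¹)
    X → Z (k = 0.145 h⁻¹, Ea = 123 kJ mol⁻¹)
    X + G → J (k = 286 M⁻¹ h⁻¹, Ea = 78.0 kJ mol⁻¹)
    (constants at 90 °C)

One part of teal's loss is the turning of X into Z: with that step taken away, teal ends at 58.4%, not 28.3%. Concentration is part of the gap between the flasks: with the difference in concentration of X taken away, teal at blue's concentration ends at 17.7%, not 28.3%. Across 0.523 of load, that is 20 percentage points per power of ten. A teal charged with 5.57 mM gains 0.269 of load, so this slope gives a move of 5.4 points. The simulated move there is 5 points. The first chemist keeps a window: from 1.14 mM up to 5.57 mM, teal's J stays within 5 points.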